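The 4.0 min feed of substrate into the reagent and initiator is shorter than the half-life substrate then shows in the ash run, 12.1 min as read between 8.00 min and 15.0 min.

| flask | substrate | reagent | initiator | remark | time |
|---|---|---|---|---|---|
| ash | 0.0050 M (fed, over 4.0 min) | 1.8 equiv | 3.8 mol% | run made earlier |  |
| maple | 0.0075 M (fed, over 4.0 min) | 1.8 equiv | 3.8 mol% | run made earlier |  |
| flask | 0.010 M (fed, over 4.0 min) | 1.80 equiv | 3.8 mol% |  | 30 min |

| run | time / min | target / % | substrate / % |
|---|---|---|---|
| ash | 8.00 | 60.9 | 37.8 |
| ash | 15.0 | 73.9 | 25.3 |
| ash | 25.0 | 83.5 | 17.7 |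
| ash | 30.0 | 84.8 | 15.3 |
| maple | 8.00 | 63.7 | 38.2 |
| maple | 15.0 | 76.2 | 25.0 |
| maple | 25.0 | 83.5 | 18.8 |
| maple | 30.0 | 84.7 | 13.2 |

(each reading ± 1 percentage point)

1. amount of target in the flask at 30 min, in percent of the substrate charged
2. amount of substrate in the flask at 30 min, in percent of the substrate charged
3. concentration of reagent at 30 min, in M



The next rung is longer: the ash readings from 15.0 min to 30.0 min give 20.7 min. The 30 min of the run is longer again; the ash run ends with 15.3 % substrate and the maple run with 13.2 %.

The readings give substrate and target, not reagent, so reagent has to be reckoned. The reagent margin, [reagent] minus [substrate] with the whole charge counted as fed, is 0.00800 M in this flask. A step taking one of each leaves this margin unchanged, and while it is positive substrate is the limiting reagent. My own reckoning adds the ash run's last substrate reading to the margin and gives 0.00953 M reagent at 30 min. That number stands on an unchanged margin, so [reagent] is the thing to watch in a repeat.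

The forecast, “I expect the same curve”, gives 85 % target (81 % to 88.5 %), 15 % substrate (11.5 % to 19 %) and 0.0095 M reagent (0.0088 M to 0.0103 M).

The flask gives 83.9 % target, 15.8 % substrate and 0.00182 M reagent, which is below the forecast's range.

    initiator → 2 initiating radical (k = 0.00130 /min)
    substrate + initiating radical → capped initiator + first chain carrier (k = 3.70 × 10⁵ /M/s)
    reagent + first chain carrier ⇌ target + second chain carrier (K = 5.40, k = 1.40 × 10⁵ /M/s)
    substrate + second chain carrier → by-product + first chain carrier (k = 2.80 × 10⁵ /M/min)
    2 first chain carrier → ended chains (k = 1.90 × 10⁶ /M/s)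
    2 reagent → homo dimer (k = 3.50 /M/min)

In the flask the margin has shrunk to 2.44 × 10⁻⁴ M, and the homo dimer holds 0.00778 M of reagent, half of that turnover up to 30 min being done by 2.38 min. The flask is not at rest: at 300 min it holds 3.11 % substrate, 94.4 % target and 1.52 × 10⁻⁴ M reagent. The margin has then crossed zero, to −1.59 × 10⁻⁴ M, and reagent has become the limiting reagent.

The same flask with 0.450 equiv of reagent has a margin of −0.00550 M from its charges, which leaves 55.0 % of its substrate unmatched by the reagent charged. It gives 59.2 % substrate, 40.6 % target and 5.80 × 10⁻⁵ M reagent.

The data were computed with made-up constants; the scatter is artificial.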